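**Retrosynthetic overview**

1. The target is a (2S,4R)-2,4-trans 7,3',4'-trihydroxyflavan joined through its C4 to C8 of (+)-catechin. The last C–C bond made is C4–C8, by Friedel–Crafts attack of tetra-O-benzyl-(+)-catechin on the (2S)-flavan-4-yl cation, followed by global debenzylation.
2. Only the upper pyran ring is built. It is cut across C2–C3 and O1–C8a into aldehyde 4 (O1=C2 carrying the catechol ring) and the four-atom unit C3=C4(OSiMe3)–C4a=C8a(F) of silyl enol ether 3. These are joined in one flask by a catalytic enantioselective Mukaiyama aldol and a fluoride-relayed SNAr closure, a formal hetero-[4+2] with loss of Me3SiF.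
3. Enabling feature: C4 of the upper unit is a benzylic carbon on C4a of ring A, ortho to C8a and para to the C7 oxygen. As a ketone it makes C3 an enol nucleophile and activates a fluorine on C8a for ipso substitution. As an alcohol it later ionises, stabilised by O1 and O7, for the C4–C8 bond.
4. Stereochemistry: upper C2 comes from the aldol catalyst; upper C4 is relayed from C2 by attack anti to the C2 aryl group; lower C2 and C3 are bought with (+)-catechin. Both benzene rings of the upper unit and all rings of catechin are purchased.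

Key step: step 3

Assumption: the oxazaborolidinone from N-tosyl-(R)-tryptophan is taken to direct the enol ether to the Si face of aldehyde 4, which gives the (S)-aldolate; if the opposite sense is found, the catalyst from (S)-tryptophan is used instead.

**Step 1**
Reactants: 1 1-(2-fluoro-4-hydroxyphenyl)ethan-1-one
Product: 2 1-[4-(benzyloxy)-2-fluorophenyl]ethan-1-one
Conditions: BnBr, K2CO3, DMF, 23 °C
Reagents that add atoms: benzyl bromide, BrCc1ccccc1
Why: Williamson ether synthesis, in which the phenoxide of 1 (the only site ionised by carbonate) should be benzylated cleanly without forming a stereocentre.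

**Step 2**
Reactants: 2 1-[4-(benzyloxy)-2-fluorophenyl]ethan-1-one
Product: 3 ({1-[4-(benzyloxy)-2-fluorophenyl]ethenyl}oxy)trimethylsilane
Conditions: TMSOTf, Et3N, CH2Cl2, 0 °C; non-aqueous work-up
Reagents that add atoms: trimethylsilyl trifluoromethanesulfonate, C[Si](C)(C)OS(=O)(=O)C(F)(F)F
Why: soft enolisation and O-silylation of an aryl methyl ketone with a silyl triflate and an amine base should give the only possible silyl enol ether, with no stereocentre formed.

**Step 3**
Reactants: 3 ({1-[4-(benzyloxy)-2-fluorophenyl]ethenyl}oxy)trimethylsilane; 4 3,4-bis(benzyloxy)benzaldehyde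
Product: 6 (2S)-7-(benzyloxy)-2-[3,4-bis(benzyloxy)phenyl]chroman-4-one, via silyl aldol ether 5 (not isolated)
Conditions: B-butyl oxazaborolidinone from N-tosyl-(R)-tryptophan (20 mol %), EtCN, −78 °C; then CsF (0.5 equiv), DMF, −20 → 23 °C
Reagents that add atoms: none
Why: Proposed new method: the boron catalyst binds aldehyde 4 and enol ether 3 should add through C3 to its Si face (C2–C3 bond, Mukaiyama aldol with silyl transfer to the aldolate oxygen, giving 5); fluoride then removes silicon and the C2 alkoxide should displace the fluorine on C8a by addition–elimination through a Meisenheimer adduct stabilised by the ortho C4 ketone (O1–C8a bond), the expelled fluoride carrying the chain so that Me3SiF is the only by-product. The closest known reaction types are the aldol–dihydropyranone annulation of 1-alkoxy-3-siloxydienes with aldehydes (Mukaiyama aldol, then oxa-Michael addition–elimination), here with the aryl C–F bond in the role of the alkoxy-bearing diene terminus, and the fluoride-catalysed SNAr etherification of silyl ethers with ortho-acyl aryl fluorides, whose nitrogen counterpart closes 4-quinolones. The pyranone ring closes in a six-membered exo mode by ipso attack of the oxygen on ring carbon C8a. The only new stereocentre, C2, is set by the chiral catalyst (catalyst control, S) and cannot change in the ring closure because the C2–O bond is never broken. The step needs ring closure to win over retro-aldol cleavage and over elimination to the chalcone: the silyl ether keeps the aldolate masked until fluoride is added at low temperature, only a catalytic amount of free alkoxide is present at any time, and the ortho carbonyl should make the intramolecular substitution fast.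

**Step 4**
Reactants: 6 (2S)-7-(benzyloxy)-2-[3,4-bis(benzyloxy)phenyl]chroman-4-one
Product: 7 (2S,4S)-7-(benzyloxy)-2-[3,4-bis(benzyloxy)phenyl]chroman-4-ol
Conditions: NaBH4, THF/MeOH, 0 °C
Reagents that add atoms: none
Why: borohydride reduction of a flavanone, in which hydride should add axially on the face opposite the equatorial C2 aryl group to give the 2,4-cis alcohol (substrate control), a configuration that is erased on ionisation in step 6.

**Step 5**
Reactants: 8 (+)-catechin
Product: 9 (2R,3S)-5,7-bis(benzyloxy)-2-[3,4-bis(benzyloxy)phenyl]chroman-3-ol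
Conditions: BnBr (4.2 equiv), K2CO3, DMF, −10 → 23 °C, argon
Reagents that add atoms: benzyl bromide, BrCc1ccccc1
Why: Williamson ether synthesis, in which carbonate ionises the four phenols but not the secondary C3 alcohol, so the tetrabenzyl ether with free 3-OH should result while the bought C2 and C3 centres stay untouched.

**Step 6**
Reactants: 7 (2S,4S)-7-(benzyloxy)-2-[3,4-bis(benzyloxy)phenyl]chroman-4-ol; 9 (2R,3S)-5,7-bis(benzyloxy)-2-[3,4-bis(benzyloxy)phenyl]chroman-3-ol (3 equiv)
Product: 10 (2R,3S)-5,7-bis(benzyloxy)-8-{(2S,4R)-7-(benzyloxy)-2-[3,4-bis(benzyloxy)phenyl]chroman-4-yl}-2-[3,4-bis(benzyloxy)phenyl]chroman-3-ol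
Conditions: TMSOTf (0.2 equiv), 4 Å MS, CH2Cl2, −78 → −40 °C
Reagents that add atoms: none
Why: Friedel–Crafts alkylation in which the C4 hydroxyl of 7 leaves as water (taken up by the sieves) to give the C4 benzylic cation, stabilised by O1 and the para C7 oxygen; the phloroglucinol-type ring of 9 should attack through C8, its less hindered free position, along the pseudo-axial path on the face opposite the equatorial C2 aryl group, giving the 2,4-trans (4R) product by substrate control as in Lewis-acid interflavan couplings of benzylated flavan units.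

**Step 7**
Reactants: 10 (2R,3S)-5,7-bis(benzyloxy)-8-{(2S,4R)-7-(benzyloxy)-2-[3,4-bis(benzyloxy)phenyl]chroman-4-yl}-2-[3,4-bis(benzyloxy)phenyl]chroman-3-ol
Product: 11 (2R,3S)-2-(3,4-dihydroxyphenyl)-8-[(2S,4R)-2-(3,4-dihydroxyphenyl)-7-hydroxychroman-4-yl]chroman-3,5,7-triol
Conditions: H2 (1 atm), Pd(OH)2/C, THF/MeOH, 23 °C; filtration under argon, Sephadex LH-20
Reagents that add atoms: none
Why: hydrogenolysis of the seven aryl benzyl ethers under neutral conditions at room temperature should free all phenols without touching the four stereocentres or the cyclic benzylic ethers.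

**Compound list**

1 | 1-(2-fluoro-4-hydroxyphenyl)ethan-1-one | CC(=O)c1ccc(O)cc1F | starting material
2 | 1-[4-(benzyloxy)-2-fluorophenyl]ethan-1-one | CC(=O)c1ccc(OCc2ccccc2)cc1F | intermediate
3 | ({1-[4-(benzyloxy)-2-fluorophenyl]ethenyl}oxy)trimethylsilane | C=C(O[Si](C)(C)C)c1ccc(OCc2ccccc2)cc1F | intermediate
4 | 3,4-bis(benzyloxy)benzaldehyde | O=Cc1ccc(OCc2ccccc2)c(OCc2ccccc2)c1 | starting material
5 | (3S)-1-[4-(benzyloxy)-2-fluorophenyl]-3-[3,4-bis(benzyloxy)phenyl]-3-[(trimethylsilyl)oxy]propan-1-one | O=C(C[C@H](O[Si](C)(C)C)c1ccc(OCc2ccccc2)c(OCc2ccccc2)c1)c1ccc(OCc2ccccc2)cc1F | intermediate (not isolated)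
6 | (2S)-7-(benzyloxy)-2-[3,4-bis(benzyloxy)phenyl]chroman-4-one | O=C1C[C@@H](c2ccc(OCc3ccccc3)c(OCc3ccccc3)c2)Oc2cc(OCc3ccccc3)ccc21 | intermediate
7 | (2S,4S)-7-(benzyloxy)-2-[3,4-bis(benzyloxy)phenyl]chroman-4-ol | O[C@H]1C[C@@H](c2ccc(OCc3ccccc3)c(OCc3ccccc3)c2)Oc2cc(OCc3ccccc3)ccc21 | intermediate
8 | (+)-catechin, (2R,3S)-2-(3,4-dihydroxyphenyl)chroman-3,5,7-triol | Oc1cc(O)c2c(c1)O[C@H](c1ccc(O)c(O)c1)[C@@H](O)C2 | starting material
9 | (2R,3S)-5,7-bis(benzyloxy)-2-[3,4-bis(benzyloxy)phenyl]chroman-3-ol | C(c1ccccc1)Oc1cc(OCc2ccccc2)c2c(c1)O[C@H](c1ccc(OCc3ccccc3)c(OCc3ccccc3)c1)[C@@H](O)C2 | intermediate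
10 | (2R,3S)-5,7-bis(benzyloxy)-8-{(2S,4R)-7-(benzyloxy)-2-[3,4-bis(benzyloxy)phenyl]chroman-4-yl}-2-[3,4-bis(benzyloxy)phenyl]chroman-3-ol | C(c1ccccc1)Oc1ccc2c(c1)O[C@H](c3ccc(OCc4ccccc4)c(OCc4ccccc4)c3)C[C@H]2c3c(OCc4ccccc4)cc(OCc4ccccc4)c4c3O[C@H](c3ccc(OCc5ccccc5)c(OCc5ccccc5)c3)[C@@H](O)C4 | intermediate
11 | (2R,3S)-2-(3,4-dihydroxyphenyl)-8-[(2S,4R)-2-(3,4-dihydroxyphenyl)-7-hydroxychroman-4-yl]chroman-3,5,7-triol (CNP0227165.4) | Oc1ccc2c(c1)O[C@H](c1ccc(O)c(O)c1)C[C@H]2c1c(O)cc(O)c2c1O[C@H](c1ccc(O)c(O)c1)[C@@H](O)C2 | target

**Step count and risks**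

Total step count: 7. Longest linear sequence: 6 steps (steps 1, 2, 3, 4, 6, 7 from compound 1); the catechin branch is 3 steps (5, 6, 7).

Steps most likely to fail:

1. Step 3 (proposed new method). After the aldolate is unmasked, retro-aldol cleavage or elimination to the open-chain enone may outrun ring closure. Facial selectivity in the aldol with an electron-rich aldehyde may also be incomplete; any (2R) material carried forward would end as a diastereomer after step 6 and should be separable there. Fallback with known chemistry, setting out from 4 and returning at 7: Claisen–Schmidt condensation of 4 with purchased 4'-(benzyloxy)-2'-hydroxyacetophenone F1 (KOH, EtOH, 23 °C) should give the 2'-hydroxychalcone F2. NaOAc in refluxing EtOH should close it by oxa-Michael addition to the racemic flavanone F3. Kinetic resolution by asymmetric transfer hydrogenation ([RhCl(Cp*)(TsDPEN)], HCO2H/Et3N, EtOAc, 23 °C, catalyst enantiomer matched to the (2S) ketone) should reduce the (2S) enantiomer to 7 and leave the (2R)-flavanone F4, which is returned to F3 through F2 with base.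

2. Step 6. Attack through C6 of the catechin ring, approach on the wrong face of the cation, or self-condensation of the electrophile through its own ring A would lower regio- and facial selectivity. Fallback setting out from 7 and returning at 11: hydrogenolysis of 7 (H2, Pd/C, EtOAc with a trace of Et3N to hold back cleavage of the C4–O bond, 23 °C, stopped once the three benzyl ethers are cleaved) should give the free (2S,4S)-2-(3,4-dihydroxyphenyl)chroman-4,7-diol F5. This is condensed without protecting groups with an excess of 8 in 0.1 M aqueous HCl/EtOH at 23 °C through its para-quinone methide. This biomimetic coupling should give 11 directly, to be separated from regio- and stereoisomers on Sephadex LH-20 and by reversed-phase HPLC.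

3. Step 7. Hydrogenolysis of seven benzyl ethers may stall at partly benzylated stages, and the free polyphenol may be lost by air oxidation during isolation. Fallback setting out from 10 and returning at 11: the crude hydrogenolysis mixture is acetylated in the same flask (Ac2O, pyridine, 23 °C) to the octaacetate F6, which should be stable in air and purifiable on silica. Methanolysis (K2CO3, degassed MeOH, 0 °C, argon, then acidic resin) should then return 11.

**Further compounds**

F1 | step 3 | 1-[4-(benzyloxy)-2-hydroxyphenyl]ethan-1-one (purchased) | CC(=O)c1ccc(OCc2ccccc2)cc1O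
F2 | step 3 | (E)-1-[4-(benzyloxy)-2-hydroxyphenyl]-3-[3,4-bis(benzyloxy)phenyl]prop-2-en-1-one | O=C(/C=C/c1ccc(OCc2ccccc2)c(OCc2ccccc2)c1)c1ccc(OCc2ccccc2)cc1O
F3 | step 3 | rac-7-(benzyloxy)-2-[3,4-bis(benzyloxy)phenyl]chroman-4-one | O=C1CC(c2ccc(OCc3ccccc3)c(OCc3ccccc3)c2)Oc2cc(OCc3ccccc3)ccc21
F4 | step 3 | (2R)-7-(benzyloxy)-2-[3,4-bis(benzyloxy)phenyl]chroman-4-one | O=C1C[C@H](c2ccc(OCc3ccccc3)c(OCc3ccccc3)c2)Oc2cc(OCc3ccccc3)ccc21
F5 | step 6 | (2S,4S)-2-(3,4-dihydroxyphenyl)chroman-4,7-diol | O[C@H]1C[C@@H](c2ccc(O)c(O)c2)Oc2cc(O)ccc21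
F6 | step 7 | octaacetate of 11 | CC(=O)Oc1ccc2c(c1)O[C@H](c1ccc(OC(C)=O)c(OC(C)=O)c1)C[C@H]2c1c(OC(C)=O)cc(OC(C)=O)c2c1O[C@H](c1ccc(OC(C)=O)c(OC(C)=O)c1)[C@@H](OC(C)=O)C2
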